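The C8–C10 triad is built from L-glyceraldehyde, the ten-membered ring and the lactone are closed together by a chromium-mediated allylation, and the furanone is formed in the last step.

The synthesis rests on disconnecting the O–C3 bond of the 3(2H)-furanone (ring O, C3, C2, C1, C10): the C10 tertiary hydroxyl is placed across a ten-membered carbocycle from a strained C2≡C3 alkyne that becomes conjugated to the C1 ketone. In one operation, chemoselective oxidation of the C1 propargylic carbinol and gold-catalysed transannular 5-endo-dig hydroalkoxylation release the cycloalkyne strain and turn the carbocycle into the furanone and its nine-membered oxa-bridged partner ring. The precursor, a cyclodec-4-en-2-yne-1,8,10-triol fused to the α-methylene lactone, comes from a CrCl2-mediated macrocyclisation; the C8–C10 triad derives from 2-C-methyl-L-ribonolactone.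

Key step: step 19

Remarks.
- Locants: C1 = furanone carbonyl carbon; C2=C3 = furanone alkene (C3 bears the ring oxygen); C4(CH3)=C5; C6 = lactone O–CH; C7 = ring-fusion CH; C8 = CH–OH; C9 = CH–O-acyl; C10 = C(CH3)–O; C11–C13 = α-methylene lactone carbons.
- Abbreviations: TES = triethylsilyl, TBS = tert-butyldimethylsilyl, PMB = 4-methoxybenzyl.
- Assumption: (S)-glyceraldehyde acetonide 1 is taken as commercially available (otherwise one step from 5,6-O-isopropylidene-L-gulono-1,4-lactone with NaIO4).
- C1 in 9–30 and C7 in 13 and 18 are epimer mixtures; both centres are erased later.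

Step 1
Reactants: 1 (S)-glyceraldehyde acetonide; 2 ethyl 2-[bis(2,2,2-trifluoroethoxy)phosphoryl]propanoate
Product: 3 ethyl (Z)-3-[(4R)-2,2-dimethyl-1,3-dioxolan-4-yl]-2-methylprop-2-enoate
Conditions: KN(SiMe3)2, 18-crown-6, THF, −78 °C
Reagents that add atoms: none
Why: Still–Gennari olefination: the electron-poor phosphonate with a dissociated potassium base eliminates irreversibly from the kinetic adduct and should give the (Z)-trisubstituted enoate (ester cis to C8) without touching the C8 stereocentre.

Step 2
Reactants: 3 (Z)-enoate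
Product: 5 2-C-methyl-L-ribono-1,4-lactone, via dihydroxy ester 4 (not isolated)
Conditions: OsO4 (2 mol %), N-methylmorpholine N-oxide, acetone–H2O, rt; then 2 M HCl, 50 °C
Reagents that add atoms: N-methylmorpholine N-oxide C[N+]1([O-])CCOCC1; water O
Why: Upjohn dihydroxylation adds both oxygens syn to the (Z)-alkene from the face anti to the allylic C8–O bond (allylic hydrogen in the alkene plane, the empirical rule for osmylation of allylic ethers), which should set C9 and C10 in the all-erythro L-ribo array, and aqueous acid then cleaves the acetonide so that the C8 hydroxyl closes the γ-lactone.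

Step 3
Reactants: 5 2-C-methyl-L-ribono-1,4-lactone
Product: 6 2,3,5-tris-O-(triethylsilyl)-2-C-methyl-L-ribono-1,4-lactone
Conditions: Et3SiOTf (3.6 equiv), 2,6-lutidine, CH2Cl2, −78 → 0 °C
Reagents that add atoms: triethylsilyl trifluoromethanesulfonate CC[Si](CC)(CC)OS(=O)(=O)C(F)(F)F
Why: Exhaustive silylation with a silyl triflate masks C7–OH, C9–OH and the tertiary C10–OH, which would otherwise form a lactol with the later C7 aldehyde.

Step 4
Reactants: 6 tris-TES lactone
Product: 7 2,3,5-tris-O-(triethylsilyl)-2-C-methyl-L-ribofuranose (anomer mixture)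
Conditions: iBu2AlH (1.2 equiv), CH2Cl2, −78 °C
Reagents that add atoms: none
Why: Partial reduction of a lactone with iBu2AlH at −78 °C stops at the tetrahedral aluminium hemiacetal, which gives the lactol on work-up.

Step 5
Reactants: 7 lactol; 8 ethynylmagnesium bromide
Product: 9 alkynyl diol HC3≡C2–C1H(OH)–C10(CH3)(OTES)–C9H(OTES)–C8H(OH)–C7H2OTES
Conditions: HC≡CMgBr (5 equiv), THF, −20 → 0 °C
Reagents that add atoms: none
Why: The magnesium lactolate opens to the hydroxy aldehyde, which undergoes Grignard addition to give the propargylic alcohol as an inconsequential C1 epimer mixture, the low temperature and magnesium counter-ion being chosen to suppress silyl migration.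

Step 6
Reactants: 9 alkynyl diol
Product: 10 1,8-bis-O-TBS ether of 9
Conditions: tBuMe2SiOTf (2.5 equiv), 2,6-lutidine, CH2Cl2, −78 → 0 °C
Reagents that add atoms: tert-butyldimethylsilyl trifluoromethanesulfonate CC(C)(C)[Si](C)(C)OS(=O)(=O)C(F)(F)F
Why: Silylation of the two secondary hydroxyls gives TBS ethers that will outlast the later selective removal of the TES groups.

Step 7
Reactants: 10 bis-TBS tris-TES ether
Product: 11 C7 aldehyde (C1–OTBS, C8–OTBS, C9–OTES, C10–OTES, terminal alkyne)
Conditions: (COCl)2, DMSO, CH2Cl2, −78 → −30 °C; then Et3N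
Reagents that add atoms: none
Why: Under Swern conditions the activated sulfoxide attacks the least hindered silyl ether oxygen, so the primary TES ether is converted directly into the aldehyde while secondary and tertiary silyl ethers remain (chemoselective Swern oxidation of primary TES ethers).

Step 8
Reactants: 11 C7 aldehyde; 12 methyl acrylate
Product: 13 Morita–Baylis–Hillman alcohol (C7H(OH)–C11(=C13H2)–CO2CH3)
Conditions: DABCO (1 equiv), methyl acrylate (neat), rt, several days
Reagents that add atoms: none
Why: Morita–Baylis–Hillman reaction: DABCO adds to the acrylate and the ammonium enolate adds to the α-silyloxy aldehyde, the new C7 carbinol forming as an epimer mixture that is erased in step 12.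

Step 9
Reactants: 14 but-2-yn-1-ol
Product: 16 (Z)-3-iodobut-2-en-1-ol, via cyclic vinylalanate 15 (not isolated)
Conditions: NaAlH2(OCH2CH2OCH3)2, THF, 0 °C → rt; EtOAc; then I2, −78 °C
Reagents that add atoms: iodine II
Why: Alkoxide-directed trans-hydroalumination places aluminium on C3 cis to the CH2O group in a five-membered alanate, and iodinolysis with retention gives the (Z)-vinyl iodide.

Step 10
Reactants: 16 (Z)-3-iodobut-2-en-1-ol
Product: 17 (Z)-3-iodobut-2-enal
Conditions: MnO2, CH2Cl2, rt, dark
Reagents that add atoms: none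
Why: MnO2 oxidises the allylic alcohol to the enal under neutral conditions without Z/E isomerisation.

Step 11
Reactants: 13 Morita–Baylis–Hillman alcohol; 17 (Z)-3-iodobut-2-enal
Product: 18 (Z)-enynal (C6HO–C5H=C4(CH3)–C3≡C2–C1H(OTBS)–, otherwise as 13)
Conditions: PdCl2(PPh3)2 (5 mol %), CuI (10 mol %), Et3N, THF, rt
Reagents that add atoms: none
Why: Sonogashira coupling of the terminal alkyne with the reactive β-iodo enal proceeds at room temperature with retention of the (Z)-alkene geometry and tolerates the acrylate and the free allylic alcohol.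

Step 12
Reactants: 18 (Z)-enynal
Product: 19 (Z)-allylic bromide (C8H(OTBS)–C7H=C11(CO2CH3)–C13H2Br)
Conditions: N-bromosuccinimide, Me2S, CH2Cl2, −20 → 0 °C
Reagents that add atoms: N-bromosuccinimide O=C1CCC(=O)N1Br
Why: Corey–Kim-type bromination: the alkoxysulfonium salt of the allylic alcohol is displaced by bromide with allylic transposition (SN2′) to the conjugated, thermodynamically favoured (Z)-2-(bromomethyl)enoate, which removes the C7 stereocentre.

Step 13
Reactants: 19 (Z)-allylic bromide
Product: 21 macrolactone (cyclodec-4-en-2-yne fused 12,6-olide; C1–OTBS, C8–OTBS, C9–OTES, C10–OTES), via macrocyclic hydroxy ester 20 (not isolated)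
Conditions: CrCl2 (10 equiv), THF (0.003 M, slow addition), rt; work-up, then PPTS (cat.), CH2Cl2, rt
Reagents that add atoms: none
Why: Divalent chromium converts the allylic bromide into an allylchromium species that adds through C7 to the C6 aldehyde (intramolecular Nozaki–Hiyama, Barbier-type allylation), closing the ten-membered carbocycle; the chair-like transition state, biased by the C8 silyloxy stereocentre and the rigid (Z)-enyne tether, should give the anti adduct with (6R,7S) configuration, and the C6 oxygen then closes the trans-fused α-methylene-γ-lactone with loss of methanol.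

Step 14
Reactants: 21 macrolactone
Product: 22 9,10-diol (C1–OTBS and C8–OTBS retained)
Conditions: HF·pyridine, pyridine, THF, 0 °C
Reagents that add atoms: none
Why: Buffered HF·pyridine cleaves TES ethers far faster than secondary TBS ethers (selective desilylation), freeing C9–OH and the tertiary C10–OH.

Step 15
Reactants: 23 3-methylfuran-2(5H)-one
Product: 26 4-methoxybenzyl (Z)-4-acetoxy-2-methylbut-2-enoate, via sodium hydroxy-enoate 24 (not isolated), via PMB hydroxy-enoate 25 (not isolated)
Conditions: NaOH (1.0 equiv), H2O–MeOH, rt, evaporation; 4-MeOC6H4CH2Cl, NaI (cat.), DMF, rt; then Ac2O, pyridine, 0 °C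
Reagents that add atoms: sodium hydroxide [Na+].[OH-]; 4-methoxybenzyl chloride COc1ccc(CCl)cc1; acetic anhydride CC(=O)OC(C)=O
Why: Saponification of the butenolide gives the hydroxy carboxylate with the (Z)-geometry fixed by the ring, O-alkylation of the carboxylate forms the ester without activating the acid (which would relactonise), and acetylation caps the primary hydroxyl.

Step 16
Reactants: 26 PMB (Z)-4-acetoxy-2-methylbut-2-enoate
Product: 27 (Z)-4-acetoxy-2-methylbut-2-enoic acid
Conditions: CF3CO2H, anisole, CH2Cl2, 0 °C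
Reagents that add atoms: none
Why: Acidolysis of the PMB ester (benzylic cation trapped by anisole) frees the acid while the acetate and the (Z)-alkene are untouched.

Step 17
Reactants: 22 9,10-diol; 27 (Z)-4-acetoxy-2-methylbut-2-enoic acid
Product: 29 C9 (Z)-4-acetoxy-2-methylbut-2-enoate ester (C10–OH free; C1–OTBS, C8–OTBS), via mixed anhydride 28 (not isolated)
Conditions: 2,4,6-Cl3C6H2COCl, Et3N, toluene, rt; then 22, toluene, 70 °C
Reagents that add atoms: none
Why: Yamaguchi esterification: the mixed anhydride acylates the secondary C9 hydroxyl (the tertiary C10 hydroxyl is too hindered), and heating without a nucleophilic pyridine catalyst is the established way to avoid Z→E isomerisation of angelate-type acids.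

Step 18
Reactants: 29 C9 ester
Product: 30 1,8,10-triol (C9 ester retained)
Conditions: HF·pyridine, THF, 0 °C → rt
Reagents that add atoms: none
Why: Fluoride-mediated desilylation removes both TBS ethers under mildly acidic conditions that should not promote 1,2-acyl migration or touch the esters.

Step 19
Reactants: 30 1,8,10-triol
Product: 32 CNP0523348.1 (target), via cyclic hydroxy ynone 31 (not isolated)
Conditions: MnO2, CH2Cl2, rt; filtration; then Ph3PAuNTf2 (5 mol %), CH2Cl2, rt
Reagents that add atoms: none
Why: MnO2 oxidises only the propargylic C1 carbinol (C8–OH is an unactivated secondary alcohol, C10–OH is tertiary) to the strained ten-membered α′-hydroxy ynone 31; cationic monovalent gold then coordinates the C2≡C3 triple bond, the C10 hydroxyl adds to C3 anti to gold, and protodeauration at C2 releases the furanone and the catalyst. The closest known reaction type is the gold-catalysed cycloisomerisation of γ-hydroxyalkynones to 3(2H)-furanones, applied here transannularly. The furanone ring (O, C3, C2, C1, C10) closes in a 5-endo-dig mode by O–C3 bond formation, which at the same time divides the carbocycle into the furanone and the nine-membered oxa-bridged ring. No stereocentre is created: C10 keeps the configuration set in step 2 and the C2=C3 geometry is dictated by the ring. The step needs chemoselective oxidation and attack by the C10 hydroxyl only; the acylated C9 oxygen cannot compete in a 6-endo sense, C8–OH could only form a seven-membered ring, and relief of cycloalkyne strain in 31 should drive the closure.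

Compound list
1 | (S)-2,2-dimethyl-1,3-dioxolane-4-carbaldehyde | O=C[C@H]1OC(C)(C)OC1 | starting material
2 | ethyl 2-[bis(2,2,2-trifluoroethoxy)phosphoryl]propanoate | CCOC(=O)C(C)P(=O)(OCC(F)(F)F)OCC(F)(F)F | starting material
3 | ethyl (Z)-3-[(4R)-2,2-dimethyl-1,3-dioxolan-4-yl]-2-methylprop-2-enoate | CCOC(=O)/C(C)=C\[C@H]1OC(C)(C)OC1 | intermediate
4 | ethyl (2S,3S)-3-[(4S)-2,2-dimethyl-1,3-dioxolan-4-yl]-2,3-dihydroxy-2-methylpropanoate | CCOC(=O)[C@@](C)(O)[C@@H](O)[C@H]1OC(C)(C)OC1 | intermediate (not isolated)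
5 | 2-C-methyl-L-ribono-1,4-lactone, (3S,4S,5S)-3,4-dihydroxy-5-(hydroxymethyl)-3-methyloxolan-2-one | O=C1[C@@](C)(O)[C@@H](O)[C@H](CO)O1 | intermediate
6 | 2,3,5-tris-O-(triethylsilyl)-2-C-methyl-L-ribono-1,4-lactone | O=C1[C@@](C)(O[Si](CC)(CC)CC)[C@@H](O[Si](CC)(CC)CC)[C@H](CO[Si](CC)(CC)CC)O1 | intermediate
7 | 2,3,5-tris-O-(triethylsilyl)-2-C-methyl-L-ribofuranose (anomer mixture) | OC1[C@@](C)(O[Si](CC)(CC)CC)[C@@H](O[Si](CC)(CC)CC)[C@H](CO[Si](CC)(CC)CC)O1 | intermediate
8 | ethynylmagnesium bromide | C#C[Mg]Br | starting material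
9 | alkynyl diol (C1–OH epimers, C8–OH; C7, C9, C10 O-TES) | C#CC(O)[C@@](C)(O[Si](CC)(CC)CC)[C@@H](O[Si](CC)(CC)CC)[C@@H](O)CO[Si](CC)(CC)CC | intermediate
10 | 1,8-bis-O-TBS ether of 9 | C#CC(O[Si](C)(C)C(C)(C)C)[C@@](C)(O[Si](CC)(CC)CC)[C@@H](O[Si](CC)(CC)CC)[C@@H](O[Si](C)(C)C(C)(C)C)CO[Si](CC)(CC)CC | intermediate
11 | C7 aldehyde | C#CC(O[Si](C)(C)C(C)(C)C)[C@@](C)(O[Si](CC)(CC)CC)[C@@H](O[Si](CC)(CC)CC)[C@@H](O[Si](C)(C)C(C)(C)C)C=O | intermediate
12 | methyl acrylate | C=CC(=O)OC | starting material
13 | Morita–Baylis–Hillman alcohol (C7 epimers) | C#CC(O[Si](C)(C)C(C)(C)C)[C@@](C)(O[Si](CC)(CC)CC)[C@@H](O[Si](CC)(CC)CC)[C@@H](O[Si](C)(C)C(C)(C)C)C(O)C(=C)C(=O)OC | intermediate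
14 | but-2-yn-1-ol | CC#CCO | starting material
15 | sodium cyclic vinylalanate (2-oxa-1-aluminacyclopent-4-ene ate complex) | [Na+].COCCO[Al-]1(OCCOC)OCC=C1C | intermediate (not isolated)
16 | (Z)-3-iodobut-2-en-1-ol | OC/C=C(/C)I | intermediate
17 | (Z)-3-iodobut-2-enal | O=C/C=C(/C)I | intermediate
18 | (Z)-enynal with Morita–Baylis–Hillman alcohol terminus | O=C/C=C(/C)C#CC(O[Si](C)(C)C(C)(C)C)[C@@](C)(O[Si](CC)(CC)CC)[C@@H](O[Si](CC)(CC)CC)[C@@H](O[Si](C)(C)C(C)(C)C)C(O)C(=C)C(=O)OC | intermediate
19 | (Z)-enynal (Z)-2-(bromomethyl)enoate | O=C/C=C(/C)C#CC(O[Si](C)(C)C(C)(C)C)[C@@](C)(O[Si](CC)(CC)CC)[C@@H](O[Si](CC)(CC)CC)[C@@H](O[Si](C)(C)C(C)(C)C)/C=C(\CBr)C(=O)OC | intermediate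
20 | macrocyclic C6 hydroxy methyl ester | COC(=O)C(=C)[C@H]1[C@H](O)/C=C(/C)C#CC(O[Si](C)(C)C(C)(C)C)[C@@](C)(O[Si](CC)(CC)CC)[C@@H](O[Si](CC)(CC)CC)[C@H]1O[Si](C)(C)C(C)(C)C | intermediate (not isolated)
21 | macrolactone (C1–OTBS, C8–OTBS, C9–OTES, C10–OTES) | C=C1C(=O)O[C@@H]2/C=C(/C)C#CC(O[Si](C)(C)C(C)(C)C)[C@@](C)(O[Si](CC)(CC)CC)[C@@H](O[Si](CC)(CC)CC)[C@@H](O[Si](C)(C)C(C)(C)C)[C@@H]12 | intermediate
22 | macrolactone 9,10-diol (C1–OTBS, C8–OTBS) | C=C1C(=O)O[C@@H]2/C=C(/C)C#CC(O[Si](C)(C)C(C)(C)C)[C@@](C)(O)[C@@H](O)[C@@H](O[Si](C)(C)C(C)(C)C)[C@@H]12 | intermediate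
23 | 3-methylfuran-2(5H)-one | CC1=CCOC1=O | starting material
24 | sodium (Z)-4-hydroxy-2-methylbut-2-enoate | [Na+].[O-]C(=O)/C(C)=C\CO | intermediate (not isolated)
25 | 4-methoxybenzyl (Z)-4-hydroxy-2-methylbut-2-enoate | COc1ccc(COC(=O)/C(C)=C\CO)cc1 | intermediate (not isolated)
26 | 4-methoxybenzyl (Z)-4-acetoxy-2-methylbut-2-enoate | COc1ccc(COC(=O)/C(C)=C\COC(C)=O)cc1 | intermediate
27 | (Z)-4-acetoxy-2-methylbut-2-enoic acid | CC(=O)OC/C=C(/C)C(=O)O | intermediate
28 | (Z)-4-acetoxy-2-methylbut-2-enoic 2,4,6-trichlorobenzoic anhydride | CC(=O)OC/C=C(/C)C(=O)OC(=O)c1c(Cl)cc(Cl)cc1Cl | intermediate (not isolated)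
29 | macrolactone C9 ester (C10–OH; C1–OTBS, C8–OTBS) | C=C1C(=O)O[C@@H]2/C=C(/C)C#CC(O[Si](C)(C)C(C)(C)C)[C@@](C)(O)[C@@H](OC(=O)/C(C)=C\COC(C)=O)[C@@H](O[Si](C)(C)C(C)(C)C)[C@@H]12 | intermediate
30 | macrolactone 1,8,10-triol C9 ester | C=C1C(=O)O[C@@H]2/C=C(/C)C#CC(O)[C@@](C)(O)[C@@H](OC(=O)/C(C)=C\COC(C)=O)[C@@H](O)[C@@H]12 | intermediate
31 | ten-membered α′-hydroxy ynone | C=C1C(=O)O[C@@H]2/C=C(/C)C#CC(=O)[C@@](C)(O)[C@@H](OC(=O)/C(C)=C\COC(C)=O)[C@@H](O)[C@@H]12 | intermediate (not isolated)
32 | CNP0523348.1, (4Z,6R,7R,8S,9S,10S)-9-[(Z)-4-acetoxy-2-methylbut-2-enoyloxy]-8-hydroxy-1-oxo-3,10-epoxygermacra-2,4,11(13)-trien-12,6-olide | C=C1C(=O)O[C@@H]2/C=C(/C)C3=CC(=O)[C@@](C)(O3)[C@@H](OC(=O)/C(C)=C\COC(C)=O)[C@@H](O)[C@@H]12 | target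

Total step count: 19. Longest linear sequence: 15 steps (steps 1–8, 11–14 and 17–19, from compound 1).

Steps most likely to fail

Step 13. Ring closure may be outrun by oligomerisation because of the transannular strain of the forming cyclodecenyne, or the aldehyde face may be poorly discriminated so that C6/C7 form with the wrong relative configuration.

Step 17. Acylation of the C9 hydroxyl, flanked by the quaternary C10 and the silylated C8, may be too slow, and forcing conditions may isomerise the (Z)-acyl donor. Fallback: the enoate is built on the substrate. Diol 22 is acylated at C9 with the small sp3 donor 2-[bis(2,2,2-trifluoroethoxy)phosphoryl]propanoic acid (EDC, DMAP, CH2Cl2; ketene-type activation) to the phosphonate ester F1. A Still–Gennari olefination of F1 with 2-oxoethyl acetate (K2CO3, 18-crown-6, toluene, −20 → 0 °C) should then give the (Z)-enoate and return to ester 29.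

Step 8. Addition to the hindered α-silyloxy aldehyde may be so slow that enolisation by the amine epimerises C8. Fallback: the amine-catalysed reaction is replaced by a stoichiometric vinylmetal addition. Aldehyde 11 is added to [α-(methoxycarbonyl)vinyl]diisobutylaluminium, preformed from methyl propiolate and iBu2AlH with N-methylmorpholine N-oxide in THF at 0 °C; this gives alcohol 13 directly within hours and without base.

Further compounds
F1 | step 17 | macrolactone C9 2-[bis(2,2,2-trifluoroethoxy)phosphoryl]propanoate (C10–OH; C1–OTBS, C8–OTBS) | C=C1C(=O)O[C@@H]2/C=C(/C)C#CC(O[Si](C)(C)C(C)(C)C)[C@@](C)(O)[C@@H](OC(=O)C(C)P(=O)(OCC(F)(F)F)OCC(F)(F)F)[C@@H](O[Si](C)(C)C(C)(C)C)[C@@H]12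
F0 | step 8 | none | none
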